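**Plan**

1. Lettering: phenanthrene rings A (C5–C8, OMe on C7), B (C9/C10) and C (C1–C4, Cl on C2, OH on C3); ring E is the chlorinated phenol ring on C6, ring D the phenol ring on C4. The twelve-membered ring runs C4–C4a–C4b–C5–C6, two carbons of ring E, CH2CH2, three carbons of ring D.
2. Retrosynthesis: (i) the C4–ring D biaryl bond, formed last across a temporary O–Si(tBu)2–O bridge between the C3 oxygen and the ring D oxygen; (ii) the CH2–CH2 bridge (Wittig, then diimide); (iii) the C6–ring E bond (Suzuki–Miyaura); (iv) ring B, by C10–C10a (Friedel–Crafts closure) and C4a–C4b (Suzuki–Miyaura).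
3. Forward: A–C biaryl → ring B (phenanthrene) → ring E on C6 → ring D through the two-carbon bridge → 17-membered silylene-bridged ring → palladium-catalysed C–H arylation closes the twelve-membered ring → fluoride and acid free the three phenols.
4. Enabling feature: the oxygen on C3 of ring C and the oxygen of ring D both stand ortho to the bond to be made (a 2,2'-biphenol), so one silicon atom turns the twelve-membered closure into a seven-membered one. Cl on C2 blocks the only other ortho position of the C3 oxygen, and ring D is a para-substituted phenol whose coupling carbon is marked by one bromine.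
5. Stereochemistry: the target has no stereocentre; the alkene isomers from the two Wittig steps disappear on aromatisation or reduction.

Key step: step 16

Assumption: the target SMILES gives no descriptor for the twisted biaryl axes, so no axial configuration is controlled and the racemic material is made.

**Route**

Step 1
Reactants: 1 3-bromo-4-hydroxybenzaldehyde
Product: 2 3-bromo-4-[(triisopropylsilyl)oxy]benzaldehyde
Conditions: iPr3SiCl, imidazole, DMF, rt
Reagents that add atoms: triisopropylsilyl chloride, CC(C)[Si](Cl)(C(C)C)C(C)C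
Why: Imidazole-promoted silylation of the phenol; the triisopropylsilyl ether withstands ylide, base and diimide and is later removed by fluoride without loss of the MOM group.

Step 2
Reactants: 2 3-bromo-4-[(triisopropylsilyl)oxy]benzaldehyde
Product: 3 {3-bromo-4-[(triisopropylsilyl)oxy]phenyl}methanol
Conditions: NaBH4, MeOH/THF, 0 °C
Reagents that add atoms: none
Why: Borohydride reduction of the aldehyde to the benzylic alcohol, with the aryl bromide and the silyl ether untouched.

Step 3
Reactants: 3 {3-bromo-4-[(triisopropylsilyl)oxy]phenyl}methanol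
Product: 5 {3-bromo-4-[(triisopropylsilyl)oxy]benzyl}triphenylphosphonium bromide, via benzyl bromide 4 (not isolated)
Conditions: CBr4, PPh3, CH2Cl2, 0 °C → rt; then PPh3, toluene, 90 °C
Reagents that add atoms: carbon tetrabromide, BrC(Br)(Br)Br; triphenylphosphine, c1ccc(cc1)P(c1ccccc1)c1ccccc1
Why: Appel bromination of the benzylic alcohol under neutral conditions followed by SN2 quaternisation of PPh3 by bromide 4, the standard access to benzylic Wittig salts.

Step 4
Reactants: 6 2-bromo-4-chlorophenol
Product: 7 2-bromo-4-chloro-1-(methoxymethoxy)benzene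
Conditions: MeOCH2Cl, iPr2NEt, CH2Cl2, 0 °C → rt
Reagents that add atoms: chloromethyl methyl ether, COCCl
Why: Base-mediated O-alkylation of the phenol by the chloromethyl ether; the MOM ether tolerates amide bases, ylides, palladium couplings and fluoride and leaves with acid in the last step.

Step 5
Reactants: 7 2-bromo-4-chloro-1-(methoxymethoxy)benzene
Product: 9 2-bromo-6-chloro-3-(methoxymethoxy)benzaldehyde, via aryllithium 8 (not isolated)
Conditions: LiN(iPr)2, THF, −78 °C; then DMF, −78 → −20 °C; aq. NH4Cl
Reagents that add atoms: N,N-dimethylformamide, CN(C)C=O; lithium diisopropylamide, CC(C)N([Li])C(C)C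
Why: The hydrogen between Br and Cl is the most acidic of 7, so LiN(iPr)2 at −78 °C should give aryllithium 8 at that carbon (the most stabilised anion, which leaves no driving force for halogen migration) and DMF formylates it, a directed ortho-lithiation followed by formylation.

Step 6
Reactants: 10 4-bromo-3-methoxybenzaldehyde
Product: 11 4-bromo-2-iodo-5-methoxybenzaldehyde
Conditions: N-iodosuccinimide, CF3CO2H, rt, dark
Reagents that add atoms: N-iodosuccinimide, O=C1CCC(=O)N1I
Why: Electrophilic aromatic iodination should go para to the methoxy group, the only activated position that is not wedged between two substituents, and puts iodine ortho to the formyl group where the next coupling needs it.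

Step 7
Reactants: 11 4-bromo-2-iodo-5-methoxybenzaldehyde; 12 (4-chloro-3-hydroxyphenyl)boronic acid
Product: 13 5-bromo-4'-chloro-3'-hydroxy-4-methoxybiphenyl-2-carbaldehyde
Conditions: Pd(PPh3)4 (3 mol %), Na2CO3 (aq.), DME, 60 °C, 1.0 equiv of 12
Reagents that add atoms: none
Why: Suzuki–Miyaura coupling in which zerovalent palladium with PPh3 inserts into the C–I bond far faster than into C–Br or C–Cl, so with one equivalent of 12 only the C4a–C4b biaryl bond should form and the free phenol is tolerated.

Step 8
Reactants: 13 5-bromo-4'-chloro-3'-hydroxy-4-methoxybiphenyl-2-carbaldehyde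
Product: 14 5'-bromo-4-chloro-4'-methoxy-2'-(2-methoxyethenyl)biphenyl-3-ol (E/Z mixture)
Conditions: MeOCH2PPh3Cl (3 equiv), KOtBu (3 equiv), THF, 0 °C → rt
Reagents that add atoms: (methoxymethyl)triphenylphosphonium chloride, COC[P+](c1ccccc1)(c1ccccc1)c1ccccc1.[Cl-]
Why: Wittig methoxymethylenation adds the one carbon that becomes C10; the excess ylide covers the acidic phenol and both enol ether isomers converge in step 9.

Step 9
Reactants: 14 5'-bromo-4-chloro-4'-methoxy-2'-(2-methoxyethenyl)biphenyl-3-ol
Product: 16 6-bromo-2-chloro-7-methoxyphenanthren-3-ol, via dihydrophenanthrene methyl ether 15 (not isolated)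
Conditions: MeSO3H, CH2Cl2, 0 °C → rt
Reagents that add atoms: none
Why: Protonation of the enol ether gives an oxocarbenium ion that ring C should attack para to its hydroxyl in a six-membered Friedel–Crafts closure (the alternative ortho position lies between OH and the biaryl bond), and loss of methanol from 15 aromatises ring B, a cyclodehydration of the Bradsher type.

Step 10
Reactants: 16 6-bromo-2-chloro-7-methoxyphenanthren-3-ol
Product: 17 2-chloro-7-methoxy-6-(4,4,5,5-tetramethyl-1,3,2-dioxaborolan-2-yl)phenanthren-3-ol
Conditions: B2pin2, Pd(dppf)Cl2 (5 mol %; dppf = 1,1'-bis(diphenylphosphino)ferrocene), KOAc, 1,4-dioxane, 90 °C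
Reagents that add atoms: bis(pinacolato)diboron, CC1(C)OB(OC1(C)C)B1OC(C)(C)C(C)(C)O1
Why: Miyaura borylation of the aryl bromide, in which KOAc does not activate the product for further coupling and the dppf-ligated catalyst leaves the C–Cl bond and the phenol alone.

Step 11
Reactants: 17 2-chloro-7-methoxy-6-(4,4,5,5-tetramethyl-1,3,2-dioxaborolan-2-yl)phenanthren-3-ol; 9 2-bromo-6-chloro-3-(methoxymethoxy)benzaldehyde
Product: 18 6-chloro-2-(7-chloro-6-hydroxy-2-methoxyphenanthren-3-yl)-3-(methoxymethoxy)benzaldehyde
Conditions: Pd(dppf)Cl2 (5 mol %), K3PO4, 1,4-dioxane/H2O, 85 °C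
Reagents that add atoms: none
Why: Suzuki–Miyaura coupling in which the bromide of 9, activated by the ortho formyl group, should react in preference to all three C–Cl bonds and give the biaryl with three ortho substituents, a substitution level that such 2-bromobenzaldehydes reach routinely.

Step 12
Reactants: 18 6-chloro-2-(7-chloro-6-hydroxy-2-methoxyphenanthren-3-yl)-3-(methoxymethoxy)benzaldehyde; 5 {3-bromo-4-[(triisopropylsilyl)oxy]benzyl}triphenylphosphonium bromide
Product: 20 6-{2-[2-(3-bromo-4-{[triisopropylsilyl]oxy}phenyl)ethenyl]-3-chloro-6-(methoxymethoxy)phenyl}-2-chloro-7-methoxyphenanthren-3-ol (E/Z mixture), via ylide 19 (not isolated)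
Conditions: NaN(SiMe3)2 (2.5 equiv; the first equivalent forms the sodium phenoxide of 18), 5 (1.4 equiv), THF, −78 °C → rt
Reagents that add atoms: none
Why: Wittig olefination of the aldehyde by the semi-stabilised benzylic ylide 19 joins ring D through what becomes the two-carbon bridge, and the alkene geometry is immaterial because step 13 saturates the double bond.

Step 13
Reactants: 20 stilbene (E/Z mixture)
Product: 21 6-{2-[2-(3-bromo-4-{[triisopropylsilyl]oxy}phenyl)ethyl]-3-chloro-6-(methoxymethoxy)phenyl}-2-chloro-7-methoxyphenanthren-3-ol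
Conditions: TsNHNH2 (excess, in portions), NaOAc, DME/H2O, reflux
Reagents that add atoms: none
Why: Diimide generated from the sulfonohydrazide delivers two hydrogens to the C=C bond in a concerted syn transfer and, unlike hydrogenation over a metal, cannot cleave C–Br or C–Cl bonds.

Step 14
Reactants: 21 bibenzyl silyl ether
Product: 22 6-{2-[2-(3-bromo-4-hydroxyphenyl)ethyl]-3-chloro-6-(methoxymethoxy)phenyl}-2-chloro-7-methoxyphenanthren-3-ol
Conditions: Bu4NF, THF, 0 °C
Reagents that add atoms: none
Why: Fluoride cleaves the aryl silyl ether (formation of the strong Si–F bond) while the methoxymethyl ether, the methyl ether and the halides are inert.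

Step 15
Reactants: 22 bisphenol
Product: 24 silylene-bridged macrocycle (22 in which the C3 oxygen of the phenanthrene and the ring D oxygen are both bonded to one Si(tBu)2; 17-membered ring; ring D keeps Br ortho to its oxygen), via silyl triflate 23 (not isolated)
Conditions: tBu2Si(OTf)2 (1.05 equiv, slow addition), 2,6-lutidine, CH2Cl2 (2 mM), 0 °C → reflux
Reagents that add atoms: di-tert-butylsilyl bis(trifluoromethanesulfonate), CC(C)(C)[Si](OS(=O)(=O)C(F)(F)F)(OS(=O)(=O)C(F)(F)F)C(C)(C)C
Why: Double O-silylation of the two phenols by the bis(triflate), the silylene formation known for diols and biphenols, with slow addition at high dilution to favour the 17-membered ring over oligomers and 2,6-lutidine to buffer the triflic acid so that the MOM ether survives.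

Step 16
Reactants: 24 silylene-bridged macrocycle
Product: 25 bridged macrocycle (24 in which Br is lost and the ring D carbon ortho to oxygen is bonded to phenanthrene C4; it contains a 2,2-di-tert-butyldibenzo[d,f][1,3,2]dioxasilepine unit and the twelve-membered ring of the target; ring E oxygen as MOM ether)
Conditions: Pd(OAc)2 (10 mol %), PPh3 (20 mol %), Cs2CO3, tBuCO2H (30 mol %), mesitylene (5 mM), 120 °C
Reagents that add atoms: none
Why: Zerovalent palladium formed from Pd(OAc)2 and PPh3 inserts into the ring D C–Br bond next to the silyloxy group, pivalate replaces bromide on palladium, and a concerted metalation–deprotonation at the phenanthrene C4–H followed by reductive elimination forms the C4–C(ring D) bond. The closest known reaction type is the silicon-tethered intramolecular palladium-catalysed C–H arylation of (2-bromoaryloxy)(aryloxy)di-tert-butylsilanes to dibenzo[d,f][1,3,2]dioxasilepines, a carboxylate-assisted direct arylation used to make unsymmetrical 2,2'-biphenols. The seven-membered dioxasilepine ring closes through an eight-membered palladacycle, and the same C–C bond closes the twelve-membered carbocycle by contraction of the 17-membered bridged ring, so the strained ring is reached by a seven-membered instead of a twelve-membered closure. No stereocentre is formed, and the cisoid arrangement of the two oxygens that the bridge imposes on the new biaryl axis is the one the twelve-membered ring needs anyway. The step needs site selectivity on ring C, secured because C2 carries chlorine and C4–H is the only position ortho to the bridged oxygen, and chemoselectivity for C–Br over the two C–Cl bonds, secured by the weakly donating PPh3 ligand; ring closure should win over oligomer formation because both partners are held in one bridged ring.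

Step 17
Reactants: 25 bridged macrocycle
Product: 27 CNP0310669.0 (target), via MOM ether 26 (not isolated)
Conditions: Bu4NF, THF, 0 °C → rt; then HCl, MeOH, 45 °C (under argon)
Reagents that add atoms: none
Why: Fluoride cleaves both Si–O(aryl) bonds of the bridge to release the 2,2'-biphenol 26, and acid-catalysed acetal exchange in methanol then removes the MOM group, neither reagent touching the aryl methyl ether or the chlorides.

**Compound list**

1 | 3-bromo-4-hydroxybenzaldehyde | O=Cc1ccc(O)c(Br)c1 | starting material
2 | 3-bromo-4-[(triisopropylsilyl)oxy]benzaldehyde | CC(C)[Si](Oc1ccc(C=O)cc1Br)(C(C)C)C(C)C | intermediate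
3 | {3-bromo-4-[(triisopropylsilyl)oxy]phenyl}methanol | CC(C)[Si](Oc1ccc(CO)cc1Br)(C(C)C)C(C)C | intermediate
4 | [2-bromo-4-(bromomethyl)phenoxy]triisopropylsilane (benzyl bromide, not isolated) | CC(C)[Si](Oc1ccc(CBr)cc1Br)(C(C)C)C(C)C | intermediate
5 | {3-bromo-4-[(triisopropylsilyl)oxy]benzyl}triphenylphosphonium bromide | CC(C)[Si](Oc1ccc(C[P+](c2ccccc2)(c2ccccc2)c2ccccc2)cc1Br)(C(C)C)C(C)C.[Br-] | intermediate
6 | 2-bromo-4-chlorophenol | Oc1ccc(Cl)cc1Br | starting material
7 | 2-bromo-4-chloro-1-(methoxymethoxy)benzene | COCOc1ccc(Cl)cc1Br | intermediate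
8 | [2-bromo-6-chloro-3-(methoxymethoxy)phenyl]lithium (not isolated) | COCOc1ccc(Cl)c([Li])c1Br | intermediate
9 | 2-bromo-6-chloro-3-(methoxymethoxy)benzaldehyde | COCOc1ccc(Cl)c(C=O)c1Br | intermediate
10 | 4-bromo-3-methoxybenzaldehyde | COc1cc(C=O)ccc1Br | starting material
11 | 4-bromo-2-iodo-5-methoxybenzaldehyde | COc1cc(C=O)c(I)cc1Br | intermediate
12 | (4-chloro-3-hydroxyphenyl)boronic acid | OB(O)c1ccc(Cl)c(O)c1 | starting material
13 | 5-bromo-4'-chloro-3'-hydroxy-4-methoxybiphenyl-2-carbaldehyde | COc1cc(C=O)c(cc1Br)-c1ccc(Cl)c(O)c1 | intermediate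
14 | 5'-bromo-4-chloro-4'-methoxy-2'-(2-methoxyethenyl)biphenyl-3-ol (E/Z mixture) | COC=Cc1cc(OC)c(Br)cc1-c1ccc(Cl)c(O)c1 | intermediate
15 | 6-bromo-2-chloro-7,10-dimethoxy-9,10-dihydrophenanthren-3-ol (racemic, not isolated) | COC1Cc2cc(OC)c(Br)cc2-c2cc(O)c(Cl)cc21 | intermediate
16 | 6-bromo-2-chloro-7-methoxyphenanthren-3-ol | COc1cc2ccc3cc(Cl)c(O)cc3c2cc1Br | intermediate
17 | 2-chloro-7-methoxy-6-(4,4,5,5-tetramethyl-1,3,2-dioxaborolan-2-yl)phenanthren-3-ol | COc1cc2ccc3cc(Cl)c(O)cc3c2cc1B1OC(C)(C)C(C)(C)O1 | intermediate
18 | 6-chloro-2-(7-chloro-6-hydroxy-2-methoxyphenanthren-3-yl)-3-(methoxymethoxy)benzaldehyde | COc1cc2ccc3cc(Cl)c(O)cc3c2cc1-c1c(OCOC)ccc(Cl)c1C=O | intermediate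
19 | {3-bromo-4-[(triisopropylsilyl)oxy]benzylidene}triphenylphosphorane (ylide, not isolated) | CC(C)[Si](Oc1ccc(C=P(c2ccccc2)(c2ccccc2)c2ccccc2)cc1Br)(C(C)C)C(C)C | intermediate
20 | stilbene: 18 with CHO replaced by CH=CH–[3-bromo-4-(triisopropylsilyloxy)phenyl] (E/Z mixture) | COc1cc2ccc3cc(Cl)c(O)cc3c2cc1-c1c(OCOC)ccc(Cl)c1C=Cc1ccc(O[Si](C(C)C)(C(C)C)C(C)C)c(Br)c1 | intermediate
21 | bibenzyl silyl ether: 20 with the C=C bond saturated | COc1cc2ccc3cc(Cl)c(O)cc3c2cc1-c1c(OCOC)ccc(Cl)c1CCc1ccc(O[Si](C(C)C)(C(C)C)C(C)C)c(Br)c1 | intermediate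
22 | bisphenol: 6-{2-[2-(3-bromo-4-hydroxyphenyl)ethyl]-3-chloro-6-(methoxymethoxy)phenyl}-2-chloro-7-methoxyphenanthren-3-ol | COc1cc2ccc3cc(Cl)c(O)cc3c2cc1-c1c(OCOC)ccc(Cl)c1CCc1ccc(O)c(Br)c1 | intermediate
23 | 22 with the ring D oxygen carrying Si(tBu)2(OTf) (silyl triflate, not isolated) | COc1cc2ccc3cc(Cl)c(O)cc3c2cc1-c1c(OCOC)ccc(Cl)c1CCc1ccc(O[Si](OS(=O)(=O)C(F)(F)F)(C(C)(C)C)C(C)(C)C)c(Br)c1 | intermediate
24 | silylene-bridged 17-membered macrocycle (C3–O–Si(tBu)2–O–ring D; ring D bromide) | COc1cc2ccc3cc(Cl)c4cc3c2cc1-c1c(OCOC)ccc(Cl)c1CCc1ccc(c(Br)c1)O[Si](C(C)(C)C)(C(C)(C)C)O4 | intermediate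
25 | bridged macrocycle with the C4–ring D bond (dibenzodioxasilepine unit, twelve-membered ring, ring E MOM ether) | COc1cc2ccc3cc(Cl)c4c5c3c2cc1-c1c(OCOC)ccc(Cl)c1CCc1ccc(c-5c1)O[Si](C(C)(C)C)(C(C)(C)C)O4 | intermediate
26 | target with its ring E hydroxyl as methoxymethyl ether (not isolated) | COc1cc2ccc3cc(Cl)c(O)c4c3c2cc1-c1c(OCOC)ccc(Cl)c1CCc1ccc(O)c-4c1 | intermediate
27 | CNP0310669.0 | COc1cc2ccc3cc(Cl)c(O)c4c3c2cc1-c1c(O)ccc(Cl)c1CCc1ccc(O)c-4c1 | target

**Count and risks**

Total step count: 17. Longest linear sequence: 12 steps (steps 6 to 17, from 10).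

Step 16. The C–H palladation at the crowded C4–H inside the bridged ring may be slower than reduction of the arylpalladium bromide, so that bromine is lost without ring closure. The fallback sets out from 21 and comes back at 26; it gives up the bridge and makes the same bond by a Suzuki–Miyaura macrocyclisation. Miyaura borylation of the ring D bromide of 21 (B2pin2, Pd(dppf)Cl2, KOAc, 1,4-dioxane) would give the ring D pinacol boronate F1. Iodination of the phenanthrol at C4, its only free ortho position, with N-iodosuccinimide would give the iodo boronate F2. Pd(PPh3)4 and Cs2CO3 in DMF/H2O at high dilution would close the twelve-membered ring to the macrocyclic triisopropylsilyl ether F3, and Bu4NF would convert F3 into 26, which the acid stage of step 17 turns into 27.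

Step 15. Silylation of the second phenol by the hindered silyl triflate 23 may be slower than silylation of a second molecule, so that open-chain oligomers grow instead of the 17-membered ring. The fallback sets out from 18 and 1 and comes back at 24; it installs the silicon bridge between two separate molecules and closes the large ring at the two-carbon bridge instead. Aldehyde 1 with an excess of tBu2Si(OTf)2 and 2,6-lutidine would give the aryloxysilyl triflate F4, which with the phenol of 18 would give the open-chain bis(aryloxy)silane dialdehyde F5. An intramolecular McMurry coupling (TiCl3, Zn–Cu couple, DME, reflux, high dilution) would give the bridged macrocyclic stilbene F6, and diimide reduction as in step 13 would give 24.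

Step 11. Transmetalation between the two ortho-substituted partners may be slow, so that protodeboronation of 17 or insertion of palladium into the formyl-activated C–Cl bond takes over. The fallback sets out from 16 and 9 and comes back at 18; it replaces the boron partner by an organozinc and works without water or base (Negishi coupling). Bromide 16 would be deprotonated at the phenol (NaH), submitted to bromine–lithium exchange (t-BuLi, THF, −78 °C) and transmetalated with ZnCl2 to the arylzinc chloride F7, which with 9 and Pd(PPh3)4 in THF at 50 °C would give 18.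

**Further compounds**

F1 | step 16 | ring D pinacol boronate of 21 (Br replaced by the dioxaborolanyl group) | COc1cc2ccc3cc(Cl)c(O)cc3c2cc1-c1c(OCOC)ccc(Cl)c1CCc1ccc(O[Si](C(C)C)(C(C)C)C(C)C)c(c1)B1OC(C)(C)C(C)(C)O1
F2 | step 16 | iodo boronate: F1 with iodine on phenanthrene C4 | COc1cc2ccc3cc(Cl)c(O)c(I)c3c2cc1-c1c(OCOC)ccc(Cl)c1CCc1ccc(O[Si](C(C)C)(C(C)C)C(C)C)c(c1)B1OC(C)(C)C(C)(C)O1
F3 | step 16 | macrocyclic triisopropylsilyl ether: 26 with its ring D oxygen silylated | COc1cc2ccc3cc(Cl)c(O)c4c3c2cc1-c1c(OCOC)ccc(Cl)c1CCc1ccc(O[Si](C(C)C)(C(C)C)C(C)C)c-4c1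
F4 | step 15 | (2-bromo-4-formylphenoxy)di-tert-butylsilyl trifluoromethanesulfonate | O=Cc1ccc(O[Si](OS(=O)(=O)C(F)(F)F)(C(C)(C)C)C(C)(C)C)c(Br)c1
F5 | step 15 | open-chain bis(aryloxy)silane dialdehyde from 18 and F4 | COc1cc2ccc3cc(Cl)c(O[Si](Oc4ccc(C=O)cc4Br)(C(C)(C)C)C(C)(C)C)cc3c2cc1-c1c(OCOC)ccc(Cl)c1C=O
F6 | step 15 | bridged macrocyclic stilbene: 24 with CH=CH in place of CH2CH2 (E/Z mixture) | COc1cc2ccc3cc(Cl)c4cc3c2cc1-c1c(OCOC)ccc(Cl)c1C=Cc1ccc(c(Br)c1)O[Si](C(C)(C)C)(C(C)(C)C)O4
F7 | step 11 | arylzinc chloride of 16 (sodium phenoxide, zinc on C6) | COc1cc2ccc3cc(Cl)c([O-])cc3c2cc1[Zn]Cl.[Na+]
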